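Readings and results are calculated for an exercise.

The green run and the ochre run differ in both charges, yet both read 0.188 M of Pdt at 12 min, with at least 0.212 M of each reactant left. So I count turnovers.

the same everywhere: Ctl 0.0200 M
- red: Sbt 0.400 M; Ptn 1.00 M
- teal: Sbt 0.240 M; Ptn 0.840 M
- green: Sbt 0.400 M; Ptn 2.00 M
- ochre: Sbt 0.600 M; Ptn 1.00 M
- amber: Sbt 1.20 M; Ptn 0.330 M; time 12 min

| run | time / min | [Pdt] / M |
|---|---|---|
| red run | 1.7 | 0.069 |
| red run | 3.4 | 0.121 |
| red run | 5.1 | 0.134 |
| red run | 6.9 | 0.155 |
| red run | 8.6 | 0.172 |
| red run | 10 | 0.171 |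
| red run | 12 | 0.175 |
| teal run | 1.7 | 0.048 |
| teal run | 3.4 | 0.078 |
| teal run | 5.1 | 0.108 |
| teal run | 6.9 | 0.116 |
| teal run | 8.6 | 0.130 |
| teal run | 10 | 0.142 |
| teal run | 12 | 0.151 |
| green run | 1.7 | 0.078 |
| green run | 3.4 | 0.121 |
| green run | 5.1 | 0.150 |
| green run | 6.9 | 0.161 |
| green run | 8.6 | 0.170 |
| green run | 10 | 0.175 |
| green run | 12 | 0.188 |
| ochre run | 1.7 | 0.087 |
| ochre run | 3.4 | 0.138 |
| ochre run | 5.1 | 0.156 |
| ochre run | 6.9 | 0.172 |
| ochre run | 8.6 | 0.186 |
| ochre run | 10 | 0.179 |
| ochre run | 12 | 0.188 |

(scatter of a reading: 0.004 M)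

- reaction order in [Ptn] at the outset, round the charge of the red run, defined at two percent of the Sbt turned into Pdt
- reaction order in [Sbt] at the outset, round the charge of the red run, defined at two percent of the Sbt turned into Pdt (one fixed amount of Pdt, the same in the runs compared)
- Pdt in the amber run at 12 min, as a share of the Sbt charged
- which of these the readings show (the substrate kills the catalyst / the catalyst dies by itself / the second partner is lost by itself / the product speeds the reaction / nothing beyond the main steps / the catalyst rests as a dimer)

- Overall: Sbt + Ptn -> Pdt, with Ctl as catalyst.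
- Constant volume, constant temperature.
- The analysis sees a species whether free or bound.
- "The second partner" is Ptn.
- An order is taken over about fifteen percent of the charge, up and down.

1. The main step by itself. Ctl turns Sbt and Ptn into Pdt and comes back. Amber then stops at its Ptn charge, the limiting reagent: 0.330 M, or 27.5% of the Sbt charged.

2. Add the loss of Ctl. The last reading of the green run, per Ctl charged, comes to 9.40; this Pdt made per Ctl charged before Ctl is lost is my turnover budget. For amber I estimate from it a ceiling of 0.188 M, lower than the Ptn charge, and the number falls to 15.7%.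

3. Ask what spends the budget. I define the spending time as the time in which the unspent budget falls by a factor e, and take it from each first reading. Red gives 3.72 min. Ochre, with the same Ptn and more Sbt, gives a shorter 2.74 min. Between these two runs the spending quickens as Sbt rises, so I choose: the substrate kills the catalyst.

4. Add the pace of the cycle. I write the spending time as a Sbt part plus a Ptn part, each inverse to its own concentration. Green has twice the Ptn of red and reads 3.17 min. So in red the Ptn part is 1.09 min and the Sbt part 2.63 min. Their shares are my orders: 0.293 in Ptn and 0.707 in Sbt, each resting on single readings with scatter 0.004 M.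

5. Add the fall of Ptn. In amber the Sbt part shrinks to 0.875 min. For Ptn I take its charge less half the ceiling, 0.236 M, which makes the Ptn part 4.62 min. My estimate of the spending time is then 5.50 min, so 12 min spends 88.7% of the budget. That gives 0.167 M, or 13.9% of the Sbt charged.

The forecast, with numbers of its own, gives orders of 0.24 in Ptn and 0.74 in Sbt, 14% for amber and "the substrate kills the catalyst", holding that “The decay therefore speeds up with Sbt”.

The simulation runs this scheme:

    Ctl + Sbt → Ctl.Sbt (10.56 L mol⁻¹ min⁻¹)
    Ctl.Sbt + Ptn → Pdt + Ctl (11.46 L mol⁻¹ min⁻¹)
    Ctl + Sbt → G + Sbt (1.116 L mol⁻¹ min⁻¹)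

Amber gives 14.2% at 12 min, the orders round the red charge are 0.33 in Ptn and 0.69 in Sbt, and the readings show that the substrate kills the catalyst. The fit in which the second partner is lost by itself leaves a residual of 4.7 scatter units and puts amber at 9.17%. Counted in turnovers, amber's Pdt at 12 min is 8.51 per Ctl, 90.5% of the budget. In the ochre run, a quarter of the Sbt is turned at 4.36 min, which costs 7.50 turnovers, 79.8% of the budget.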